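**Retrosynthetic overview**
1. Last cut: the allyl tert-alkyl ether C15(labdane)–O–C4(eudesmane). It is made by Williamson union of allylic bromide 19 (from isocupressic acid, acid masked as SEM ester) with the C4 alkoxide of 11-O-TES-cryptomeridiol 16; one fluoride step then unmasks acid and C11–OH.
2. 16 comes from bicyclic diene 13 by α-face hydration of the exocyclic C4=C15 methylene and saturation of C8=C9.
3. Key disconnection: both carbocycles of the decalin form in one cationic cascade from acyclic enyne 12. The In(III)-activated C4≡C15 alkyne closes ring A (C4–C5); the resulting C10 cation closes ring B through the C9–C10 bond at the silicon-bearing carbon of an (E)-vinylsilane (ring A, then ring B, same operation).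
4. Enabling feature: C10 is the methyl-bearing quaternary ring-fusion carbon of a trans-decalin, flanked by C5–H and C9H2 (head-to-tail isoprenoid pattern C4 / C5=C10(CH3) / C9). An (E)-C5=C10 alkene therefore delivers the C10 cation and the trans fusion, and the equatorial C7 side chain relays the one bought stereocentre to C5 and C10 (and, through the ring, to C4).
5. Enyne 12 comes from (R)-lavandulol (C7 bought; isopropenyl → C11 carbinol, CH2OH → C8=C9–SiMe3, E-methyl → C1) and 4-bromo-1-(trimethylsilyl)but-1-yne (C2, C3, C4, C15). The labdane bicycle is bought intact.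

Key step: step 8

Assumption: (R)-lavandulol, isocupressic acid and 4-bromo-1-(trimethylsilyl)but-1-yne are taken as purchasable; positions are named by eudesmane numbering in the sesquiterpene half and labdane numbering in the diterpene half.

**Route**

Step 1
Reactants: 1 (R)-lavandulol
Product: 3 (2S)-3-methyl-2-(3-methylbut-2-en-1-yl)butane-1,3-diol, via acetoxymercurial 2 (not isolated)
Conditions: Hg(OAc)2 (1.0 equiv), THF/H2O (1:1), 0 °C; then NaBH4, 3 M NaOH, 0 °C
Reagents that add atoms: water, O
Why: Oxymercuration–demercuration (Markovnikov hydration) is much faster at the 1,1-disubstituted isopropenyl group than at the trisubstituted prenyl alkene, so one equivalent of Hg(II) should give the tertiary C11 carbinol and leave the stereocentre (future C7) untouched.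

Step 2
Reactants: 3 (2S)-3-methyl-2-(3-methylbut-2-en-1-yl)butane-1,3-diol
Product: 4 bis(triethylsilyl) ether of 3
Conditions: TESOTf (2.4 equiv), 2,6-lutidine, CH2Cl2, −78 → 0 °C
Reagents that add atoms: triethylsilyl triflate, CC[Si](CC)(CC)OS(=O)(=O)C(F)(F)F
Why: Silyl triflate/lutidine silylation protects the primary and the hindered tertiary hydroxyl in one operation.

Step 3
Reactants: 4 bis(triethylsilyl) ether of 3
Product: 5 (2R)-5-methyl-2-[2-(triethylsilyloxy)propan-2-yl]hex-4-enal
Conditions: (COCl)2, DMSO, CH2Cl2, −78 → −30 °C; then i-Pr2NEt, −78 → 0 °C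
Reagents that add atoms: none
Why: Under Swern conditions a primary triethylsilyl ether is cleaved by the chlorosulfonium salt and oxidised in the same flask while the tertiary silyl ether is inert, and the hindered amine at low temperature should keep the α-stereocentre (C7) from epimerising.

Step 4
Reactants: 5 (2R)-5-methyl-2-[2-(triethylsilyloxy)propan-2-yl]hex-4-enal
Product: 6 triethyl({(3S)-2,6-dimethyl-3-[(E)-2-(trimethylsilyl)ethenyl]hept-5-en-2-yl}oxy)silane
Conditions: Me3SiCHBr2 (2 equiv), CrCl2 (8 equiv), THF, 25 °C
Reagents that add atoms: (dibromomethyl)trimethylsilane, C[Si](C)(C)C(Br)Br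
Why: Takai–Utimoto olefination with the gem-dichromium reagent converts the aldehyde into the (E)-vinylsilane under non-basic conditions, installing C9 with the silicon that later directs ring-B closure.

Step 5
Reactants: 6 triethyl({(3S)-2,6-dimethyl-3-[(E)-2-(trimethylsilyl)ethenyl]hept-5-en-2-yl}oxy)silane
Product: 7 (2E,5S,6E)-2-methyl-5-[2-(triethylsilyloxy)propan-2-yl]-7-(trimethylsilyl)hepta-2,6-dien-1-ol
Conditions: SeO2 (0.5 equiv), t-BuOOH (3 equiv), salicylic acid (cat.), CH2Cl2, 0 °C → rt
Reagents that add atoms: selenium dioxide, O=[Se]=O (oxygen donor, turned over by tert-butyl hydroperoxide, CC(C)(C)OO)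
Why: Riley-type SeO2 allylic oxidation (ene reaction, then [2,3]-sigmatropic shift) attacks the electron-rich trisubstituted alkene at its (E)-methyl group, which functionalises C1 and fixes the E geometry of C5=C10, while the vinylsilane is too electron-poor to react.

Step 6
Reactants: 7 (2E,5S,6E)-2-methyl-5-[2-(triethylsilyloxy)propan-2-yl]-7-(trimethylsilyl)hepta-2,6-dien-1-ol
Product: 8 {[(3S,5E)-7-bromo-2,6-dimethyl-3-[(E)-2-(trimethylsilyl)ethenyl]hept-5-en-2-yl]oxy}triethylsilane
Conditions: CBr4, PPh3, 2,6-lutidine (buffer), CH2Cl2, −30 → 0 °C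
Reagents that add atoms: carbon tetrabromide, BrC(Br)(Br)Br
Why: The Appel reaction converts the primary allylic alcohol into the bromide under neutral conditions without allylic transposition or loss of the silyl groups.

Step 7
Reactants: 8 {[(3S,5E)-7-bromo-2,6-dimethyl-3-[(E)-2-(trimethylsilyl)ethenyl]hept-5-en-2-yl]oxy}triethylsilane, 9 4-bromo-1-(trimethylsilyl)but-1-yne
Product: 12 triethyl({(3S,5E)-2,6-dimethyl-3-[(E)-2-(trimethylsilyl)ethenyl]undec-5-en-10-yn-2-yl}oxy)silane, via Grignard reagent 10 (not isolated), via silylalkyne 11 (not isolated)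
Conditions: 9, Mg, THF, rt; then 8, Li2CuCl4 (3 mol %), THF, −78 → 0 °C; then MeOH, K2CO3 (cat.), rt
Reagents that add atoms: none
Why: Copper-catalysed sp3–sp3 coupling (Kochi–Schlosser conditions) of the homopropargyl Grignard reagent with the primary allylic bromide should proceed at the α-carbon with retention of the E geometry, and mild methanolysis then removes only the alkynyl silicon (vinyl–Si and tertiary O–Si bonds are stable to K2CO3/MeOH).

Step 8
Reactants: 12 triethyl({(3S,5E)-2,6-dimethyl-3-[(E)-2-(trimethylsilyl)ethenyl]undec-5-en-10-yn-2-yl}oxy)silane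
Product: 13 11-(triethylsilyloxy)-5α-eudesma-4(15),8-diene (7β side chain, 10β-CH3)
Conditions: InBr3 (10 mol %), t-BuOH (1.5 equiv), CH2Cl2, −20 °C
Reagents that add atoms: none
Why: Proposed new method: InBr3 activates the terminal alkyne as a π-acid, C5 of the (E)-C5=C10 alkene attacks C4 anti to indium, the C10 cation that develops is captured by C9 (the silicon-bearing ipso carbon of the vinylsilane), the β-silyl cation at C8 expels Me3Si+ to leave the C8=C9 alkene, and t-BuOH takes up the silyl group and returns the proton that cleaves the C15–In bond to the exocyclic methylene and turns the catalyst over. The closest known reaction types are the In(III)- and Au(I)-catalysed alkyne-initiated cationic polycyclizations of 1,6-enynes that end on arenes and give the same exo-methylene trans-decalin ring A, and the vinylsilane-terminated cation–olefin cyclizations run with Brønsted or Lewis acid initiators; their combination and the silyl-to-proton relay are the untested part. Ring A closes through the C4–C5 bond in 6-exo-dig mode at the alkyne (endo with respect to the alkene), and ring B closes through the C9–C10 bond in 6-endo-trig mode at the vinylsilane. C5 and C10 are formed by anti addition across the E-alkene in a chair–chair transition state, which gives the trans ring fusion (5α-H, 10β-CH3), and their absolute sense is relayed from C7, whose bulky CMe2(OTES) group stays equatorial on the forming ring B. The selectivities needed are 6-endo over 5-exo closure of ring B (secured by silicon, which stabilises the cation only at C8 after ipso attack at C9), activation of the alkyne rather than of the alkene or the silyl ether (secured by the soft, carbophilic In(III) in the absence of strong Brønsted acid), and C–C over C–O capture of the C10 cation (favoured by the crowding around the tertiary silyl ether oxygen).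

Step 9
Reactants: 13 11-(triethylsilyloxy)-5α-eudesma-4(15),8-diene
Product: 15 11-(triethylsilyloxy)eudesm-8-en-4α-ol, via hydroperoxide 14 (not isolated)
Conditions: Mn(dpm)3 (10 mol %), PhSiH3, O2 (1 atm), i-PrOH/CH2Cl2, 0 °C; then PPh3
Reagents that add atoms: dioxygen, O=O
Why: Mukaiyama hydration (Mn–H hydrogen-atom transfer, then O2 capture) selects the 1,1-disubstituted C4=C15 alkene over the cis-1,2-disubstituted C8=C9 alkene, and the planar C4 radical should be trapped on the equatorial α-face because the axial β-face is shielded by the 1,3-diaxial C10 methyl group, which sets C4 as 4α-OH/4β-CH3.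

Step 10
Reactants: 15 11-(triethylsilyloxy)eudesm-8-en-4α-ol
Product: 16 11-(triethylsilyloxy)eudesman-4α-ol (11-O-TES-cryptomeridiol)
Conditions: H2 (1 atm), PtO2, EtOAc, rt
Reagents that add atoms: none
Why: Heterogeneous hydrogenation of the only remaining alkene (cis-disubstituted C8=C9) creates no stereocentre, and platinum is chosen because it causes little double-bond migration toward C7.

Step 11
Reactants: 17 isocupressic acid
Product: 18 [2-(trimethylsilyl)ethoxy]methyl (SEM) isocupressate
Conditions: SEMCl (1.05 equiv), i-Pr2NEt, CH2Cl2, 0 °C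
Reagents that add atoms: 2-(trimethylsilyl)ethoxymethyl chloride, C[Si](C)(C)CCOCCl
Why: O-Alkylation of the carboxylate with SEM chloride does not depend on access to the hindered axial C19 carbonyl and is much faster than etherification of the neutral allylic alcohol at 0 °C.

Step 12
Reactants: 18 SEM isocupressate
Product: 19 SEM 15-bromolabda-8(17),13E-dien-19-oate
Conditions: CBr4, PPh3, 2,6-lutidine (buffer), CH2Cl2, −20 °C
Reagents that add atoms: carbon tetrabromide, BrC(Br)(Br)Br
Why: Appel bromination of the primary allylic alcohol gives the (E)-allylic bromide without touching the exocyclic alkene or the SEM ester.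

Step 13
Reactants: 16 11-(triethylsilyloxy)eudesman-4α-ol, 19 SEM 15-bromolabda-8(17),13E-dien-19-oate
Product: 21 SEM ester and 11-O-TES ether of the target, via potassium alkoxide 20 (not isolated)
Conditions: KH, 18-crown-6 (cat.), THF, 0 °C → rt; then 19 (1.5 equiv), Bu4NI (cat.), 0 °C → rt
Reagents that add atoms: none
Why: Williamson ether synthesis: the potassium alkoxide of the equatorial tertiary C4 hydroxyl (the only free OH, C11–OH being silylated) displaces the reactive primary allylic bromide by SN2, so the C4 configuration and the E-alkene are carried over unchanged.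

Step 14
Reactants: 21 SEM ester and 11-O-TES ether of the target
Product: 22 target, CNP0156875.1
Conditions: TBAF (6 equiv), THF, 45 °C; then aq. NH4Cl/dilute HCl to pH 4
Reagents that add atoms: none
Why: Fluoride cleaves the tertiary triethylsilyl ether and triggers fragmentation of the SEM ester (loss of Me3SiF, ethene and formaldehyde) at the ester alkyl group, which frees the hindered C19 acid without hydrolysis and leaves the allyl tert-alkyl ether, the alkenes and all stereocentres untouched.

**Compound list**
1 | (R)-lavandulol, (2R)-5-methyl-2-(prop-1-en-2-yl)hex-4-en-1-ol | OC[C@H](CC=C(C)C)C(C)=C | starting material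
2 | acetoxymercurial of 1 (HgOAc on the former isopropenyl CH2, mixture at the carbinol carbon) | OC[C@H](CC=C(C)C)C(C)(O)C[Hg]OC(C)=O | intermediate
3 | (2S)-3-methyl-2-(3-methylbut-2-en-1-yl)butane-1,3-diol | OC[C@H](CC=C(C)C)C(C)(C)O | intermediate
4 | bis(triethylsilyl) ether of 3 | CC[Si](CC)(CC)OC[C@H](CC=C(C)C)C(C)(C)O[Si](CC)(CC)CC | intermediate
5 | (2R)-5-methyl-2-[2-(triethylsilyloxy)propan-2-yl]hex-4-enal | O=C[C@H](CC=C(C)C)C(C)(C)O[Si](CC)(CC)CC | intermediate
6 | triethyl({(3S)-2,6-dimethyl-3-[(E)-2-(trimethylsilyl)ethenyl]hept-5-en-2-yl}oxy)silane | C[Si](C)(C)/C=C/[C@H](CC=C(C)C)C(C)(C)O[Si](CC)(CC)CC | intermediate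
7 | (2E,5S,6E)-2-methyl-5-[2-(triethylsilyloxy)propan-2-yl]-7-(trimethylsilyl)hepta-2,6-dien-1-ol | C[Si](C)(C)/C=C/[C@H](C/C=C(\C)CO)C(C)(C)O[Si](CC)(CC)CC | intermediate
8 | {[(3S,5E)-7-bromo-2,6-dimethyl-3-[(E)-2-(trimethylsilyl)ethenyl]hept-5-en-2-yl]oxy}triethylsilane | C[Si](C)(C)/C=C/[C@H](C/C=C(\C)CBr)C(C)(C)O[Si](CC)(CC)CC | intermediate
9 | 4-bromo-1-(trimethylsilyl)but-1-yne | C[Si](C)(C)C#CCCBr | starting material
10 | [4-(trimethylsilyl)but-3-yn-1-yl]magnesium bromide | C[Si](C)(C)C#CCC[Mg]Br | intermediate
11 | 11-(trimethylsilyl) derivative of 12 (silylalkyne) | C[Si](C)(C)/C=C/[C@H](C/C=C(\C)CCCC#C[Si](C)(C)C)C(C)(C)O[Si](CC)(CC)CC | intermediate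
12 | triethyl({(3S,5E)-2,6-dimethyl-3-[(E)-2-(trimethylsilyl)ethenyl]undec-5-en-10-yn-2-yl}oxy)silane | C[Si](C)(C)/C=C/[C@H](C/C=C(\C)CCCC#C)C(C)(C)O[Si](CC)(CC)CC | intermediate
13 | 11-(triethylsilyloxy)-5α-eudesma-4(15),8-diene (7β side chain, 10β-CH3) | C=C1CCC[C@]2(C)C=C[C@@H](C(C)(C)O[Si](CC)(CC)CC)C[C@H]21 | intermediate
14 | 4α-hydroperoxy-11-(triethylsilyloxy)eudesm-8-ene | OO[C@]1(C)CCC[C@]2(C)C=C[C@@H](C(C)(C)O[Si](CC)(CC)CC)C[C@H]21 | intermediate
15 | 11-(triethylsilyloxy)eudesm-8-en-4α-ol | O[C@]1(C)CCC[C@]2(C)C=C[C@@H](C(C)(C)O[Si](CC)(CC)CC)C[C@H]21 | intermediate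
16 | 11-(triethylsilyloxy)eudesman-4α-ol (11-O-TES-cryptomeridiol) | O[C@]1(C)CCC[C@]2(C)CC[C@@H](C(C)(C)O[Si](CC)(CC)CC)C[C@H]21 | intermediate
17 | isocupressic acid, 15-hydroxylabda-8(17),13E-dien-19-oic acid | C=C1CC[C@@H]2[C@](C)(CCC[C@]2(C)C(=O)O)[C@H]1CC/C(C)=C/CO | starting material
18 | [2-(trimethylsilyl)ethoxy]methyl (SEM) isocupressate | C=C1CC[C@@H]2[C@](C)(CCC[C@]2(C)C(=O)OCOCC[Si](C)(C)C)[C@H]1CC/C(C)=C/CO | intermediate
19 | SEM 15-bromolabda-8(17),13E-dien-19-oate | C=C1CC[C@@H]2[C@](C)(CCC[C@]2(C)C(=O)OCOCC[Si](C)(C)C)[C@H]1CC/C(C)=C/CBr | intermediate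
20 | potassium 4α-alkoxide of 16 | [K+].[O-][C@]1(C)CCC[C@]2(C)CC[C@@H](C(C)(C)O[Si](CC)(CC)CC)C[C@H]21 | intermediate
21 | SEM ester and 11-O-TES ether of the target | C=C1CC[C@@H]2[C@](C)(CCC[C@]2(C)C(=O)OCOCC[Si](C)(C)C)[C@H]1CC/C(C)=C/CO[C@]1(C)CCC[C@]2(C)CC[C@@H](C(C)(C)O[Si](CC)(CC)CC)C[C@H]21 | intermediate
22 | CNP0156875.1, 15-O-(11-hydroxyeudesman-4α-yl)isocupressic acid | C=C1CC[C@@H]2[C@](C)(CCC[C@]2(C)C(=O)O)[C@H]1CC/C(C)=C/CO[C@]1(C)CCC[C@]2(C)CC[C@@H](C(C)(C)O)C[C@H]21 | target

**Step count**
Total: 14 steps. Longest linear sequence: 12 steps (steps 1–10, 13, 14, from (R)-lavandulol).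

**Steps most likely to fail**

1. Step 8 (bears the label). What may go wrong: protodesilylation of the vinylsilane by adventitious HBr before it can terminate the cascade; interruption after ring A by proton loss from the C10 cation, because ipso attack on a tertiary cation is slow; stalling of catalyst turnover if the silyl-to-proton relay fails. The fallback uses known chemistry, sets out from 8 and comes back at 13. Allylic bromide 8 is coupled, under the copper catalysis of step 7, with commercial (1,3-dioxan-2-ylethyl)magnesium bromide to give dioxane acetal F1. The acetal is opened without loss of the silyl ethers (TESOTf/2,4,6-collidine, then water) to aldehyde F2. Stoichiometric Me2AlCl (CH2Cl2, −78 °C) then brings about the aldehyde-initiated, vinylsilane-terminated Prins-type cation–olefin bicyclization, which forms the same C4–C5 and C9–C10 bonds with no turnover step and should give 15-nor-eudesm-8-en-4-ol F3 (C4 epimers, of no consequence). Dess–Martin oxidation gives ketone F4, and Wittig methylenation (Ph3P=CH2) returns diene 13.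

2. Step 13. What may go wrong: slow O-alkylation of the hindered tertiary alkoxide, with base-induced 1,4-elimination of HBr from the allylic bromide taking over. The fallback sets out from 18 (with 16) and comes back at 21. Alcohol 18 is acetylated (Ac2O, pyridine) to allylic acetate F5. This is coupled by palladium-catalysed allylic etherification (Tsuji–Trost type; Pd(OAc)2, 2-(di-tert-butylphosphino)biphenyl, THF, rt) with ethylzinc alkoxide F6, made from 16 and Et2Zn. Attack at the unhindered terminus of the π-allyl complex should give the linear E ether 21 under non-basic conditions.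

3. Step 9. What may go wrong: poor facial selectivity in the capture of the planar C4 radical by O2, or hydrogen-atom reduction of the radical instead of oxygenation. The fallback sets out from 13 and comes back at 15. It is an ionic Markovnikov hydration by oxymercuration–demercuration (Hg(OAc)2, THF/H2O; then NaBH4, NaOH) through organomercurial F7. Water should open the mercurinium ion at C4 from the equatorial α-face, and the 1,2-disubstituted C8=C9 alkene reacts far more slowly.

**Further compounds**
F1 | step 8 | 2-[(4E,7S,8E)-4-methyl-7-[2-(triethylsilyloxy)propan-2-yl]-9-(trimethylsilyl)nona-4,8-dien-1-yl]-1,3-dioxane | C[Si](C)(C)/C=C/[C@H](C/C=C(\C)CCCC1OCCCO1)C(C)(C)O[Si](CC)(CC)CC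
F2 | step 8 | (5E,8S,9E)-5-methyl-8-[2-(triethylsilyloxy)propan-2-yl]-10-(trimethylsilyl)deca-5,9-dienal | C[Si](C)(C)/C=C/[C@H](C/C=C(\C)CCCC=O)C(C)(C)O[Si](CC)(CC)CC
F3 | step 8 | 15-nor-11-(triethylsilyloxy)-5α-eudesm-8-en-4-ol (C4 epimers) | OC1CCC[C@]2(C)C=C[C@@H](C(C)(C)O[Si](CC)(CC)CC)C[C@H]21
F4 | step 8 | 15-nor-11-(triethylsilyloxy)-5α-eudesm-8-en-4-one | O=C1CCC[C@]2(C)C=C[C@@H](C(C)(C)O[Si](CC)(CC)CC)C[C@H]21
F5 | step 13 | SEM 15-acetoxylabda-8(17),13E-dien-19-oate | C=C1CC[C@@H]2[C@](C)(CCC[C@]2(C)C(=O)OCOCC[Si](C)(C)C)[C@H]1CC/C(C)=C/COC(C)=O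
F6 | step 13 | ethylzinc 4α-alkoxide of 16 | CC[Zn]O[C@]1(C)CCC[C@]2(C)CC[C@@H](C(C)(C)O[Si](CC)(CC)CC)C[C@H]21
F7 | step 9 | 15-(acetoxymercurio)-11-(triethylsilyloxy)eudesm-8-en-4α-ol | O[C@]1(C[Hg]OC(C)=O)CCC[C@]2(C)C=C[C@@H](C(C)(C)O[Si](CC)(CC)CC)C[C@H]21
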